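**Retrosynthetic overview**
1. The target is reached by acylating the C9 hydroxyl with (2R,3R)-2,3-dimethyloxirane-2-carboxylic acid (Sharpless epoxidation of angelyl alcohol) and removing a C8 silyl ether.
2. Key disconnection C9–C10: the ten-membered carbocycle is closed last by a Ni/Cr-mediated (Nozaki–Hiyama–Kishi) addition of the C10 (Z)-alkenyl iodide to the C9 aldehyde, which also sets C9.
3. Enabling feature: the two Z-trisubstituted alkenes C1=C10 and C4=C5 and the trans-fused five-membered lactone on C6–C7 fold the seco chain so that C10 meets C9; the C8 silyloxy centre next to the aldehyde steers the face.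
4. The seco aldehyde comes from a C6–C7 bond made by indium-mediated allylation of a Z hydroxy enal (masked as its lactol) with a chiral 3-(bromomethyl)butenolide, whose temporary 7,8-lactone ring fixes C6 and C7 against C8; base-induced translactonisation with epoxide closure and Swern-type epoxide opening then give the 6,7-lactone α-silyloxy aldehyde.
5. Ring order: west butenolide (temporary, fixes C4=C5 as Z) and east butenolide (temporary), then the 6,7-lactone with a temporary C8–C9 oxirane, then the ten-membered ring; the side-chain oxirane arrives preformed.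

Key step: step 15

Remark: atoms are numbered as in germacranolides (ring C1–C10, alkenes C1=C10 and C4=C5, methyls C14 on C10 and C15 on C4, acetate on C3, lactone oxygen on C6, C7 carrying C11(=C13)–C12(=O), free hydroxyl on C8, epoxy ester on C9); aldehyde 14 is taken as a commercial, freshly distilled starting material, and the copper-catalysed N–O cleavage in step 4 is assumed to release the nitrogen part as azobenzene.

**West fragment**

Step 1
Reactants: 1 but-2-yn-1-ol
Product: 3 (Z)-3-iodobut-2-en-1-ol, via cyclic alkenylalanate 2 (not isolated)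
Conditions: NaAlH2(OCH2CH2OCH3)2, THF, 0 °C → rt; then I2, −78 °C → 0 °C
Reagents that add atoms: iodine, II
Why: Hydroxyl-directed trans-hydroalumination of the propargylic alcohol places aluminium on C10 in a five-membered alanate ring cis to the CH2O group, and iodinolysis with retention should give only the Z alkenyl iodide that later fixes the C1=C10 geometry.

Step 2
Reactants: 3 (Z)-3-iodobut-2-en-1-ol
Product: 4 (Z)-1-bromo-3-iodobut-2-ene
Conditions: CBr4, PPh3, CH2Cl2, 0 °C
Reagents that add atoms: carbon tetrabromide, BrC(Br)(Br)Br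
Why: Appel bromination of the primary allylic alcohol proceeds by SN2 attack of bromide on the alkoxyphosphonium salt and leaves the alkenyl iodide and its geometry untouched.

Step 3
Reactants: 4 (Z)-1-bromo-3-iodobut-2-ene; 5 pentane-2,4-dione
Product: 7 (5Z)-6-iodohept-5-en-2-one, via alkylated dione 6 (not isolated)
Conditions: K2CO3, EtOH, reflux
Reagents that add atoms: none
Why: C-alkylation of the diketone enolate by the allylic bromide is followed in the same pot by ethoxide-induced retro-Claisen deacetylation (one-pot methyl ketone synthesis), and the alkenyl iodide is inert to carbonate.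

Step 4
Reactants: 7 (5Z)-6-iodohept-5-en-2-one
Product: 9 (3S,5Z)-3-hydroxy-6-iodohept-5-en-2-one, via aminooxy ketone 8 (not isolated)
Conditions: PhNO (slow addition, 7 in excess), D-proline (20 mol %), DMSO, rt; then CuSO4·5H2O (30 mol %), MeOH, 0 °C
Reagents that add atoms: nitrosobenzene, O=Nc1ccccc1
Why: Proline-catalysed α-aminoxylation (O-nitroso aldol) of the more substituted enamine, with the nitroso oxygen delivered by the carboxylic acid of D-proline, should set C3 as S, and copper-catalysed N–O cleavage then frees the α-hydroxy ketone without touching the stereocentre.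

Step 5
Reactants: 9 (3S,5Z)-3-hydroxy-6-iodohept-5-en-2-one; 10 (triphenylphosphoranylidene)ketene
Product: 12 (5S)-5-[(2Z)-3-iodobut-2-en-1-yl]-4-methylfuran-2(5H)-one, via ester ylide 11 (not isolated)
Conditions: toluene, 90 °C
Reagents that add atoms: none
Why: The hydroxyl adds to the ketene and the resulting ester ylide undergoes an intramolecular Wittig reaction with the methyl ketone, so the five-membered ring forces C3 and C6 to be cis on the new C4=C5 alkene (Z in the later chain).

Step 6
Reactants: 12 (5S)-5-[(2Z)-3-iodobut-2-en-1-yl]-4-methylfuran-2(5H)-one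
Product: 13 (2RS,5S)-5-[(2Z)-3-iodobut-2-en-1-yl]-4-methyl-2,5-dihydrofuran-2-ol
Conditions: i-Bu2AlH (1.05 equiv), CH2Cl2, −78 °C; neutral work-up, used crude
Reagents that add atoms: none
Why: Half-reduction of the lactone with i-Bu2AlH stops at the aluminium hemiacetal and should give the lactol that masks the Z hydroxy enal, while the alkenyl iodide and the alkenes are inert at low temperature.

**East fragment**

Step 7
Reactants: 14 (4S)-2,2-dimethyl-1,3-dioxolane-4-carbaldehyde; 15 methyl acrylate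
Product: 16 methyl 2-{(RS)-[(4S)-2,2-dimethyl-1,3-dioxolan-4-yl](hydroxy)methyl}prop-2-enoate
Conditions: DABCO (0.5 equiv), 1,4-dioxane/H2O (1:1), rt
Reagents that add atoms: none
Why: Morita–Baylis–Hillman reaction of the aldehyde with the DABCO–acrylate zwitterion; the new carbinol centre forms as a mixture that is erased in step 10, while C8 comes unchanged from the chiral pool.

Step 8
Reactants: 16 methyl 2-{(RS)-[(4S)-2,2-dimethyl-1,3-dioxolan-4-yl](hydroxy)methyl}prop-2-enoate
Product: 18 (4RS,5S)-4-hydroxy-5-(hydroxymethyl)-3-methylideneoxolan-2-one, via triol ester 17 (not isolated)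
Conditions: CF3CO2H/H2O (9:1), 0 °C → rt; then toluene azeotrope
Reagents that add atoms: none
Why: Acidic acetonide hydrolysis frees the triol, whose γ-hydroxyl (O8) should close the five-membered lactone onto the methyl ester in preference to the six-membered alternative, without touching C8.

Step 9
Reactants: 18 (4RS,5S)-4-hydroxy-5-(hydroxymethyl)-3-methylideneoxolan-2-one
Product: 19 [(2S,3RS)-3-hydroxy-4-methylidene-5-oxooxolan-2-yl]methyl 4-methylbenzenesulfonate
Conditions: TsCl (1.05 equiv), pyridine, CH2Cl2, −10 °C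
Reagents that add atoms: p-toluenesulfonyl chloride, Cc1ccc(cc1)S(Cl)(=O)=O
Why: Sulfonylation is selective for the primary hydroxyl over the secondary allylic one on steric grounds and installs the leaving group for the later epoxide closure.

Step 10
Reactants: 19 [(2S,3RS)-3-hydroxy-4-methylidene-5-oxooxolan-2-yl]methyl 4-methylbenzenesulfonate
Product: 20 [(2R)-4-(bromomethyl)-5-oxo-2,5-dihydrofuran-2-yl]methyl 4-methylbenzenesulfonate
Conditions: PBr3 (0.4 equiv), Et2O, 0 °C
Reagents that add atoms: phosphorus tribromide, BrP(Br)Br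
Why: Allylic bromination of the Morita–Baylis–Hillman-type alcohol with 1,3-transposition (SN2′) moves the alkene into the ring and gives the conjugated butenolide with a primary allylic bromide; both carbinol epimers converge and the β-oxygenated primary tosylate is too slow to be displaced.

**Union and seco aldehyde**

Step 11
Reactants: 13 (2RS,5S)-5-[(2Z)-3-iodobut-2-en-1-yl]-4-methyl-2,5-dihydrofuran-2-ol; 20 [(2R)-4-(bromomethyl)-5-oxo-2,5-dihydrofuran-2-yl]methyl 4-methylbenzenesulfonate
Product: 23 (4S,5R)-4-[(1R,2Z,4S,6Z)-1,4-dihydroxy-7-iodo-3-methylocta-2,6-dien-1-yl]-3-methylidene-5-[(tosyloxy)methyl]oxolan-2-one, via open-chain hydroxy enal 21 (not isolated), via allylindium dibromide 22 (not isolated)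
Conditions: In powder (2 equiv), 20 (1.5 equiv), THF/H2O (1:1), rt
Reagents that add atoms: none
Why: Indium-mediated Barbier allylation in which the lactol opens to the Z hydroxy enal and the allylindium reacts through its γ-carbon C7 on the ring face opposite to the CH2OTs group at C8 (sets C7 trans to C9) and through a chair-like six-membered transition state whose ring-fixed E-type allyl geometry gives the anti relation of the C6 hydroxyl to C8 (sets C6), as known for additions of 3-(bromomethyl)furan-2(5H)-ones to aldehydes.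

Step 12
Reactants: 23 (4S,5R)-4-[(1R,2Z,4S,6Z)-1,4-dihydroxy-7-iodo-3-methylocta-2,6-dien-1-yl]-3-methylidene-5-[(tosyloxy)methyl]oxolan-2-one
Product: 25 (4S,5R)-5-[(1Z,3S,5Z)-3-hydroxy-6-iodo-2-methylhepta-1,5-dien-1-yl]-3-methylidene-4-[(2R)-oxiran-2-yl]oxolan-2-one, via translactonised hydroxy tosylate 24 (not isolated)
Conditions: DBU (2.5 equiv), MeCN, 0 °C → 40 °C
Reagents that add atoms: none
Why: Base-induced translactonisation (O6 attacks the lactone carbonyl through a five-membered transition state) is made irreversible by intramolecular Williamson closure of the liberated C8 alkoxide onto the primary tosylate; no bond to a stereocentre is broken, and direct attack of O6 on C9 would need a trans-fused bicyclo[3.3.0] ring.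

Step 13
Reactants: 25 (4S,5R)-5-[(1Z,3S,5Z)-3-hydroxy-6-iodo-2-methylhepta-1,5-dien-1-yl]-3-methylidene-4-[(2R)-oxiran-2-yl]oxolan-2-one
Product: 26 (1Z,3S,5Z)-6-iodo-2-methyl-1-{(2R,3S)-4-methylidene-5-oxo-3-[(2R)-oxiran-2-yl]oxolan-2-yl}hepta-1,5-dien-3-yl acetate
Conditions: Ac2O, pyridine, DMAP (cat.), CH2Cl2, 0 °C
Reagents that add atoms: acetic anhydride, CC(=O)OC(C)=O
Why: DMAP-catalysed acylation of the only free hydroxyl installs the C3 acetate, and the oxirane and the lactone are inert to these conditions.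

Step 14
Reactants: 26 (1Z,3S,5Z)-6-iodo-2-methyl-1-{(2R,3S)-4-methylidene-5-oxo-3-[(2R)-oxiran-2-yl]oxolan-2-yl}hepta-1,5-dien-3-yl acetate
Product: 28 (1Z,3S,5Z)-6-iodo-2-methyl-1-{(2R,3S)-4-methylidene-5-oxo-3-[(1R)-2-oxo-1-[(triethylsilyl)oxy]ethyl]oxolan-2-yl}hepta-1,5-dien-3-yl acetate, via alkoxysulfonium triflate 27 (not isolated)
Conditions: DMSO (10 equiv), Et3SiOTf (1.2 equiv), CH2Cl2, −78 °C → 0 °C; then Et3N, 0 °C → rt
Reagents that add atoms: triethylsilyl trifluoromethanesulfonate, CC[Si](CC)(CC)OS(=O)(=O)C(F)(F)F; dimethyl sulfoxide, CS(C)=O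
Why: Swern-type (Kornblum) oxidative opening of a terminal epoxide, in which the silyl triflate silylates the oxirane oxygen, DMSO opens the ring by SN2 attack at the unhindered C9 and triethylamine collapses the alkoxysulfonium salt to the aldehyde, so that C8 keeps its C–O bond and configuration and emerges as the triethylsilyl ether.

**Key step**

Step 15
Reactants: 28 (1Z,3S,5Z)-6-iodo-2-methyl-1-{(2R,3S)-4-methylidene-5-oxo-3-[(1R)-2-oxo-1-[(triethylsilyl)oxy]ethyl]oxolan-2-yl}hepta-1,5-dien-3-yl acetate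
Product: 30 (3S,6R,7S,8R,9R)-3-acetoxy-9-hydroxy-8-[(triethylsilyl)oxy]germacra-1(10)Z,4Z,11(13)-trien-12,6-olide, via alkenylchromium dichloride 29 (not isolated)
Conditions: CrCl2 (12 equiv), NiCl2 (0.1 equiv), degassed DMSO, rt, syringe-pump addition of 28 (final 2 mM)
Reagents that add atoms: none
Why: Nozaki–Hiyama–Kishi reaction: zerovalent nickel (formed from NiCl2 by CrCl2) inserts into the C10–I bond with retention of the Z geometry, the alkenyl group passes to trivalent chromium, and the alkenylchromium adds to the C9 aldehyde, the chromium alkoxide being hydrolysed on work-up. The closest known reaction type is the Ni/Cr-mediated macrocyclisation of alkenyl iodide aldehydes to medium-ring and macrocyclic allylic alcohols. The ten-membered carbocycle is closed in a 10-exo-trig mode (the C=O is exocyclic to the new ring). The new stereocentre C9 is controlled by the C8 silyloxy centre together with the forming ring: the alkenylchromium should attack anti to the C8–O bond (Cornforth/polar Felkin–Anh alignment) while the ring holds C7 gauche to C10, so the chromium-bound oxygen is pushed to the periphery, anti to C7, which corresponds to the 8,9-syn (9R) carbinol. The step needs chemoselectivity for the aldehyde over lactone, acetate and the α-methylene lactone (secured by the non-basic, oxophilic alkenylchromium), ring closure over oligomerisation (secured by high dilution and by the two Z alkenes and the trans-lactone, which fold the chain), and retention of the C1=C10 geometry (secured by the configurational stability of trisubstituted alkenyl nickel and chromium species).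

**Side-chain acid**

Step 16
Reactants: 31 methyl (Z)-2-methylbut-2-enoate (methyl angelate)
Product: 32 (Z)-2-methylbut-2-en-1-ol
Conditions: i-Bu2AlH (2.2 equiv), CH2Cl2, −78 °C → 0 °C
Reagents that add atoms: none
Why: 1,2-Reduction of the conjugated ester with i-Bu2AlH gives the allylic alcohol without isomerising the Z alkene.

Step 17
Reactants: 32 (Z)-2-methylbut-2-en-1-ol
Product: 33 [(2S,3R)-2,3-dimethyloxiran-2-yl]methanol
Conditions: Ti(Oi-Pr)4 (1.0 equiv), L-(+)-diethyl tartrate (1.2 equiv), t-BuOOH, CH2Cl2, −20 °C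
Reagents that add atoms: tert-butyl hydroperoxide, CC(C)(C)OO
Why: Sharpless asymmetric epoxidation, in which L-(+)-diethyl tartrate delivers the peroxide oxygen to the bottom face of the allylic alcohol drawn with C=C vertical and CH2OH at the lower right and should give the (2S,3R)-epoxy alcohol, the Z geometry fixing the two methyl groups trans.

Step 18
Reactants: 33 [(2S,3R)-2,3-dimethyloxiran-2-yl]methanol
Product: 34 (2R,3R)-2,3-dimethyloxirane-2-carboxylic acid
Conditions: TEMPO (20 mol %), PhI(OAc)2 (2.2 equiv), MeCN/H2O (1:1), rt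
Reagents that add atoms: water, O
Why: Oxoammonium (TEMPO) oxidation takes the primary alcohol through the aldehyde hydrate to the acid under conditions that leave the oxirane and both stereocentres intact.

**Endgame**

Step 19
Reactants: 30 (3S,6R,7S,8R,9R)-3-acetoxy-9-hydroxy-8-[(triethylsilyl)oxy]germacra-1(10)Z,4Z,11(13)-trien-12,6-olide; 34 (2R,3R)-2,3-dimethyloxirane-2-carboxylic acid
Product: 36 (3S,6R,7S,8R,9R)-3-acetoxy-9-[(2R,3R)-2,3-dimethyloxirane-2-carbonyloxy]-8-[(triethylsilyl)oxy]germacra-1(10)Z,4Z,11(13)-trien-12,6-olide, via mixed anhydride 35 (not isolated)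
Conditions: 34, 2,4,6-Cl3C6H2COCl, Et3N, THF, rt; then 30, DMAP, toluene, rt → 40 °C
Reagents that add atoms: none
Why: Yamaguchi esterification, in which DMAP attacks the mixed anhydride at the less hindered epoxy-acyl carbonyl and the acylpyridinium acylates the hindered C9 hydroxyl with retention at C9, while lactone, acetate and silyl ether are inert.

Step 20
Reactants: 36 (3S,6R,7S,8R,9R)-3-acetoxy-9-[(2R,3R)-2,3-dimethyloxirane-2-carbonyloxy]-8-[(triethylsilyl)oxy]germacra-1(10)Z,4Z,11(13)-trien-12,6-olide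
Product: 37 (3S,6R,7R,8R,9R)-3-acetoxy-9-[(2R,3R)-2,3-dimethyloxirane-2-carbonyloxy]-8-hydroxygermacra-1(10)Z,4Z,11(13)-trien-12,6-olide (CNP0137407.10)
Conditions: HF·pyridine, pyridine, THF, 0 °C
Reagents that add atoms: none
Why: Fluoride-mediated cleavage of the triethylsilyl ether under buffered, mildly acidic conditions should free the C8 hydroxyl without 1,2-acyl migration from O9 to O8, oxirane opening or Michael addition to the α-methylene lactone.

**Compound list**

1 | but-2-yn-1-ol | CC#CCO | starting material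
2 | sodium 2,2-bis(2-methoxyethoxy)-3-methyl-1-oxa-2-aluminacyclopent-3-en-2-uide (cyclic alkenylalanate) | CC1=CCO[Al-]1(OCCOC)OCCOC.[Na+] | intermediate (not isolated)
3 | (Z)-3-iodobut-2-en-1-ol | OC/C=C(/C)I | intermediate
4 | (Z)-1-bromo-3-iodobut-2-ene | BrC/C=C(/C)I | intermediate
5 | pentane-2,4-dione | CC(=O)CC(C)=O | starting material
6 | 3-[(2Z)-3-iodobut-2-en-1-yl]pentane-2,4-dione | CC(=O)C(C/C=C(/C)I)C(C)=O | intermediate (not isolated)
7 | (5Z)-6-iodohept-5-en-2-one | CC(=O)CC/C=C(/C)I | intermediate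
8 | (3S,5Z)-6-iodo-3-[(phenylamino)oxy]hept-5-en-2-one | CC(=O)[C@@H](ONc1ccccc1)C/C=C(/C)I | intermediate (not isolated)
9 | (3S,5Z)-3-hydroxy-6-iodohept-5-en-2-one | CC(=O)[C@@H](O)C/C=C(/C)I | intermediate
10 | (triphenylphosphoranylidene)ketene | O=C=C=P(c1ccccc1)(c1ccccc1)c1ccccc1 | starting material
11 | (3S,5Z)-6-iodo-2-oxohept-5-en-3-yl (triphenylphosphoranylidene)acetate | CC(=O)[C@@H](OC(=O)C=P(c1ccccc1)(c1ccccc1)c1ccccc1)C/C=C(/C)I | intermediate (not isolated)
12 | (5S)-5-[(2Z)-3-iodobut-2-en-1-yl]-4-methylfuran-2(5H)-one | CC1=CC(=O)O[C@H]1C/C=C(/C)I | intermediate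
13 | (2RS,5S)-5-[(2Z)-3-iodobut-2-en-1-yl]-4-methyl-2,5-dihydrofuran-2-ol | CC1=CC(O)O[C@H]1C/C=C(/C)I | intermediate
14 | (4S)-2,2-dimethyl-1,3-dioxolane-4-carbaldehyde | CC1(C)OC[C@H](O1)C=O | starting material
15 | methyl acrylate | C=CC(=O)OC | starting material
16 | methyl 2-{(RS)-[(4S)-2,2-dimethyl-1,3-dioxolan-4-yl](hydroxy)methyl}prop-2-enoate | C=C(C(=O)OC)C(O)[C@@H]1COC(C)(C)O1 | intermediate
17 | methyl 2-[(1RS,2S)-1,2,3-trihydroxypropyl]prop-2-enoate | C=C(C(=O)OC)C(O)[C@@H](O)CO | intermediate (not isolated)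
18 | (4RS,5S)-4-hydroxy-5-(hydroxymethyl)-3-methylideneoxolan-2-one | C=C1C(O)[C@H](CO)OC1=O | intermediate
19 | [(2S,3RS)-3-hydroxy-4-methylidene-5-oxooxolan-2-yl]methyl 4-methylbenzenesulfonate | C=C1C(O)[C@H](COS(=O)(=O)c2ccc(C)cc2)OC1=O | intermediate
20 | [(2R)-4-(bromomethyl)-5-oxo-2,5-dihydrofuran-2-yl]methyl 4-methylbenzenesulfonate | Cc1ccc(cc1)S(=O)(=O)OC[C@@H]1OC(=O)C(CBr)=C1 | intermediate
21 | (2Z,4S,6Z)-4-hydroxy-7-iodo-3-methylocta-2,6-dienal (open form of 13) | O=C/C=C(/C)[C@@H](O)C/C=C(/C)I | intermediate (not isolated)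
22 | allylindium species from 20, drawn as the dibromide | Cc1ccc(cc1)S(=O)(=O)OC[C@@H]1OC(=O)C(C[In](Br)Br)=C1 | intermediate (not isolated)
23 | (4S,5R)-4-[(1R,2Z,4S,6Z)-1,4-dihydroxy-7-iodo-3-methylocta-2,6-dien-1-yl]-3-methylidene-5-[(tosyloxy)methyl]oxolan-2-one | C=C1C(=O)O[C@@H](COS(=O)(=O)c2ccc(C)cc2)[C@@H]1[C@H](O)/C=C(/C)[C@@H](O)C/C=C(/C)I | intermediate
24 | (4R,5R)-5-[(1Z,3S,5Z)-3-hydroxy-6-iodo-2-methylhepta-1,5-dien-1-yl]-4-[(1R)-1-hydroxy-2-(tosyloxy)ethyl]-3-methylideneoxolan-2-one | C=C1C(=O)O[C@H](/C=C(/C)[C@@H](O)C/C=C(/C)I)[C@H]1[C@@H](O)COS(=O)(=O)c2ccc(C)cc2 | intermediate (not isolated)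
25 | (4S,5R)-5-[(1Z,3S,5Z)-3-hydroxy-6-iodo-2-methylhepta-1,5-dien-1-yl]-3-methylidene-4-[(2R)-oxiran-2-yl]oxolan-2-one | C=C1C(=O)O[C@H](/C=C(/C)[C@@H](O)C/C=C(/C)I)[C@H]1[C@@H]2CO2 | intermediate
26 | (1Z,3S,5Z)-6-iodo-2-methyl-1-{(2R,3S)-4-methylidene-5-oxo-3-[(2R)-oxiran-2-yl]oxolan-2-yl}hepta-1,5-dien-3-yl acetate | C=C1C(=O)O[C@H](/C=C(/C)[C@@H](OC(C)=O)C/C=C(/C)I)[C@H]1[C@@H]2CO2 | intermediate
27 | {(2R)-2-[(2R,3S)-2-[(1Z,3S,5Z)-3-acetoxy-6-iodo-2-methylhepta-1,5-dien-1-yl]-4-methylidene-5-oxooxolan-3-yl]-2-[(triethylsilyl)oxy]ethoxy}dimethylsulfonium trifluoromethanesulfonate | C=C1C(=O)O[C@H](/C=C(/C)[C@@H](OC(C)=O)C/C=C(/C)I)[C@H]1[C@@H](O[Si](CC)(CC)CC)CO[S+](C)C.[O-]S(=O)(=O)C(F)(F)F | intermediate (not isolated)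
28 | (1Z,3S,5Z)-6-iodo-2-methyl-1-{(2R,3S)-4-methylidene-5-oxo-3-[(1R)-2-oxo-1-[(triethylsilyl)oxy]ethyl]oxolan-2-yl}hepta-1,5-dien-3-yl acetate | C=C1C(=O)O[C@H](/C=C(/C)[C@@H](OC(C)=O)C/C=C(/C)I)[C@H]1[C@@H](O[Si](CC)(CC)CC)C=O | intermediate
29 | alkenylchromium dichloride from 28 (C10–CrCl2 in place of C10–I, Z geometry retained) | C=C1C(=O)O[C@H](/C=C(/C)[C@@H](OC(C)=O)C/C=C(/C)[Cr](Cl)Cl)[C@H]1[C@@H](O[Si](CC)(CC)CC)C=O | intermediate (not isolated)
30 | (3S,6R,7S,8R,9R)-3-acetoxy-9-hydroxy-8-[(triethylsilyl)oxy]germacra-1(10)Z,4Z,11(13)-trien-12,6-olide | C=C1C(=O)O[C@@H]2/C=C(/C)[C@@H](OC(C)=O)C/C=C(/C)[C@@H](O)[C@H](O[Si](CC)(CC)CC)[C@@H]12 | intermediate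
31 | methyl (Z)-2-methylbut-2-enoate | C/C=C(C)\C(=O)OC | starting material
32 | (Z)-2-methylbut-2-en-1-ol | C/C=C(C)\CO | intermediate
33 | [(2S,3R)-2,3-dimethyloxiran-2-yl]methanol | OC[C@]1(C)O[C@@H]1C | intermediate
34 | (2R,3R)-2,3-dimethyloxirane-2-carboxylic acid | OC(=O)[C@]1(C)O[C@@H]1C | intermediate
35 | (2R,3R)-2,3-dimethyloxirane-2-carboxylic 2,4,6-trichlorobenzoic anhydride | O=C(OC(=O)[C@]1(C)O[C@@H]1C)c1c(Cl)cc(Cl)cc1Cl | intermediate (not isolated)
36 | (3S,6R,7S,8R,9R)-3-acetoxy-9-[(2R,3R)-2,3-dimethyloxirane-2-carbonyloxy]-8-[(triethylsilyl)oxy]germacra-1(10)Z,4Z,11(13)-trien-12,6-olide | C=C1C(=O)O[C@@H]2/C=C(/C)[C@@H](OC(C)=O)C/C=C(/C)[C@@H](OC(=O)[C@]3(C)O[C@@H]3C)[C@H](O[Si](CC)(CC)CC)[C@@H]12 | intermediate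
37 | (3S,6R,7R,8R,9R)-3-acetoxy-9-[(2R,3R)-2,3-dimethyloxirane-2-carbonyloxy]-8-hydroxygermacra-1(10)Z,4Z,11(13)-trien-12,6-olide (CNP0137407.10) | C=C1C(=O)O[C@@H]2/C=C(/C)[C@@H](OC(C)=O)C/C=C(/C)[C@@H](OC(=O)[C@]3(C)O[C@@H]3C)[C@H](O)[C@@H]12 | target

**Totals**

Total step count: 20. Longest linear sequence: 13 steps (steps 1–6, 11–15, 19, 20).

**Steps most likely to fail, with fallbacks**

Step 15 (key ring closure). What may go wrong: oligomerisation may compete with closure of the strained ten-membered ring, and the facial selectivity at C9 may be poor or reversed if the open-chain Felkin–Anh preference (which leads to the 8,9-anti carbinol) outweighs the ring constraint. The fallback sets out from 28 and comes back at 30. The same Ni/Cr ring closure would be run without regard to the C9 configuration, giving (3S,6R,7S,8R,9S)-3-acetoxy-9-hydroxy-8-[(triethylsilyl)oxy]germacra-1(10)Z,4Z,11(13)-trien-12,6-olide F1, alone or mixed with 30. The carbinol would be oxidised with Dess–Martin periodinane to the macrocyclic enone (3S,6R,7S,8R)-3-acetoxy-9-oxo-8-[(triethylsilyl)oxy]germacra-1(10)Z,4Z,11(13)-trien-12,6-olide F2. C9 would then be set by Luche reduction (NaBH4, CeCl3·7H2O, MeOH, −78 °C). Hydride attack anti to the C8–O bond on the ketone should give the opposite carbinol configuration to alkenyl attack on the aldehyde, that is 30.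

Step 11 (fragment union). What may go wrong: the lactol may lose water to the aromatic furan under the mildly acidic aqueous conditions, may open too slowly to the enal, and the anti and facial selectivities may erode. The fallback sets out from 12 and comes back at 26; it replaces the lactol by an open-chain enal that already carries the C3 acetate. Butenolide 12 would be reduced with LiAlH4 to (2Z,4S,6Z)-7-iodo-3-methylocta-2,6-diene-1,4-diol F3 and acetylated twice (Ac2O, pyridine) to (2Z,4S,6Z)-7-iodo-3-methylocta-2,6-diene-1,4-diyl diacetate F4. The primary acetate would be removed selectively with Candida antarctica lipase B in phosphate buffer to give (2Z,4S,6Z)-1-hydroxy-7-iodo-3-methylocta-2,6-dien-4-yl acetate F5, and MnO2 oxidation would give (2Z,4S,6Z)-7-iodo-3-methyl-1-oxoocta-2,6-dien-4-yl acetate F6, which cannot close to a lactol. Indium-mediated allylation of F6 with 20 should give the 7,8-lactone adduct (1R,2Z,4S,6Z)-1-hydroxy-7-iodo-3-methyl-1-{(2R,3S)-4-methylidene-5-oxo-2-[(tosyloxy)methyl]oxolan-3-yl}octa-2,6-dien-4-yl acetate F7 (ring carbon bearing CH2OTs configured as in 23). DBU would convert it, through the translactonised hydroxy tosylate acetate F8 (not isolated), directly into 26.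

Step 14 (epoxide to α-silyloxy aldehyde). What may go wrong: the silyl triflate may ionise the allylic acetate or the allylic lactone C–O bond, DMSO may open the oxirane at C8, and the α-silyloxy aldehyde may epimerise at C8 during the base treatment. The fallback sets out from 26 and comes back at 28. The oxirane would be hydrolysed (HClO4 cat., THF/H2O, 0 °C) to the diol (1Z,3S,5Z)-1-{(2R,3R)-3-[(1R)-1,2-dihydroxyethyl]-4-methylidene-5-oxooxolan-2-yl}-6-iodo-2-methylhepta-1,5-dien-3-yl acetate F9. Both hydroxyls would be silylated (Et3SiCl, imidazole, DMF) to the bis(triethylsilyl) ether F10, and the primary silyl ether would be cleaved and oxidised in one operation under Swern conditions ((COCl)2, DMSO, then Et3N, −78 °C → −20 °C) to give 28.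

**Further compounds**

F1 | step 15 | (3S,6R,7S,8R,9S)-3-acetoxy-9-hydroxy-8-[(triethylsilyl)oxy]germacra-1(10)Z,4Z,11(13)-trien-12,6-olide | C=C1C(=O)O[C@@H]2/C=C(/C)[C@@H](OC(C)=O)C/C=C(/C)[C@H](O)[C@H](O[Si](CC)(CC)CC)[C@@H]12
F2 | step 15 | (3S,6R,7S,8R)-3-acetoxy-9-oxo-8-[(triethylsilyl)oxy]germacra-1(10)Z,4Z,11(13)-trien-12,6-olide | C=C1C(=O)O[C@@H]2/C=C(/C)[C@@H](OC(C)=O)C/C=C(/C)C(=O)[C@H](O[Si](CC)(CC)CC)[C@@H]12
F3 | step 11 | (2Z,4S,6Z)-7-iodo-3-methylocta-2,6-diene-1,4-diol | OC/C=C(/C)[C@@H](O)C/C=C(/C)I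
F4 | step 11 | (2Z,4S,6Z)-7-iodo-3-methylocta-2,6-diene-1,4-diyl diacetate | CC(=O)OC/C=C(/C)[C@@H](OC(C)=O)C/C=C(/C)I
F5 | step 11 | (2Z,4S,6Z)-1-hydroxy-7-iodo-3-methylocta-2,6-dien-4-yl acetate | OC/C=C(/C)[C@@H](OC(C)=O)C/C=C(/C)I
F6 | step 11 | (2Z,4S,6Z)-7-iodo-3-methyl-1-oxoocta-2,6-dien-4-yl acetate | O=C/C=C(/C)[C@@H](OC(C)=O)C/C=C(/C)I
F7 | step 11 | (1R,2Z,4S,6Z)-1-hydroxy-7-iodo-3-methyl-1-{(2R,3S)-4-methylidene-5-oxo-2-[(tosyloxy)methyl]oxolan-3-yl}octa-2,6-dien-4-yl acetate (configured as 23) | C=C1C(=O)O[C@@H](COS(=O)(=O)c2ccc(C)cc2)[C@@H]1[C@H](O)/C=C(/C)[C@@H](OC(C)=O)C/C=C(/C)I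
F8 | step 11 | (1Z,3S,5Z)-1-{(2R,3R)-3-[(1R)-1-hydroxy-2-(tosyloxy)ethyl]-4-methylidene-5-oxooxolan-2-yl}-6-iodo-2-methylhepta-1,5-dien-3-yl acetate | C=C1C(=O)O[C@H](/C=C(/C)[C@@H](OC(C)=O)C/C=C(/C)I)[C@H]1[C@@H](O)COS(=O)(=O)c2ccc(C)cc2
F9 | step 14 | (1Z,3S,5Z)-1-{(2R,3R)-3-[(1R)-1,2-dihydroxyethyl]-4-methylidene-5-oxooxolan-2-yl}-6-iodo-2-methylhepta-1,5-dien-3-yl acetate | C=C1C(=O)O[C@H](/C=C(/C)[C@@H](OC(C)=O)C/C=C(/C)I)[C@H]1[C@@H](O)CO
F10 | step 14 | (1Z,3S,5Z)-1-{(2R,3S)-3-[(1R)-1,2-bis[(triethylsilyl)oxy]ethyl]-4-methylidene-5-oxooxolan-2-yl}-6-iodo-2-methylhepta-1,5-dien-3-yl acetate | C=C1C(=O)O[C@H](/C=C(/C)[C@@H](OC(C)=O)C/C=C(/C)I)[C@H]1[C@@H](O[Si](CC)(CC)CC)CO[Si](CC)(CC)CC
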